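Numbering used throughout: C1 methyl-bearing fusion carbon, C2–C3 ring CH2 groups, C4 isopropyl carbinol, C5 fusion CH, C6 ester carbon, C7 CH2, C8(CH3)=C9, C10 CH2.

## Structural features

The target is a trans-fused bicyclo[5.3.0]decene in which a cyclopentane and a cycloheptene share the C1–C5 bond. The seven-membered ring carries a trisubstituted C8=C9 alkene with a methyl group on C8. Four contiguous stereocentres sit on and around the fusion: quaternary C1 (methyl), C5 (H trans to that methyl), C4 (tertiary carbinol with isopropyl, hydroxyl cis to the C1 methyl) and C6 (secondary salicylate, oxygen cis to H5). The fragile groups are the tertiary C4 alcohol (acid-promoted dehydration), the salicylate with its free phenol (acyl transfer under base), the 1,3-diol monoester pattern C4–OH/C6–O-acyl, and the ring alkene (acid, hydrogenation). Any intermediate with a carbonyl at C4 has the C6 oxygen in the β-position and an acidic H at C5, so it can epimerise or eliminate. The real difficulty is the relative configuration of C1, C5 and C6 on a conformationally loose seven-membered ring, with the quaternary C1 next to C5. The key step uses the fact that C4 lies between C3 and C5 and that C1 carries the two-carbon arm C2–C3. An aldehyde carbon (C4) on C5 and a vinyl group (C2=C3) on C1 form a 4-pentenal, and hydroacylation closes the five-membered ring by the C3–C4 bond and leaves C4 as the ketone needed for the isopropyl carbinol.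

## Logic of the disconnections

**18 ⇒ 16 + 17.** The C6–O acyl bond is cut first because the hydroxy-aryl ester is the most labile group and should be made last. This removes the arene and leaves a diol. The forward step must acylate the secondary C6 hydroxyl beside the tertiary C4 hydroxyl and must release the phenol without a separate deprotection; 17 is chosen because it carries the phenol oxygen in masked form and sheds the mask during acyl transfer.

**16 ⇒ 15 ⇒ 14.** The C4–isopropyl bond (and the O–Si bond at C6) is cut, tracing the tertiary carbinol back to a ketone. This removes one stereocentre and three carbons and arrives at the ketone that the key step delivers. The forward addition must come from the face opposite the C1 methyl and must not enolise toward C5, where the β-silyloxy group could be lost.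

**14 ⇒ 13.** The C3–C4 bond is cut. This opens the five-membered ring to an aldehyde on C5 and a vinyl group on C1 of a cycloheptene, so the bicyclic problem becomes a monocyclic one with C1, C5 and C6 already in place. The forward step must add the formyl C–H across the vinyl group with the metal at the terminal carbon, faster than decarbonylation, and without touching C5.

**13 ⇒ 12 ⇒ 11.** No skeletal bond is cut; the aldehyde is traced to a primary alcohol and the silyl ether to a free secondary alcohol. The purpose is to create the epimerisable, elimination-prone β-oxygenated aldehyde only immediately before it is used. The forward steps must distinguish a primary from a secondary hydroxyl.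

**11 ⇒ 10.** The C8=C9 double bond is cut. A trisubstituted alkene inside a seven-membered ring is a good metathesis retron, and opening it converts the ring problem into an acyclic stereotriad. The forward closure must join the allyl and 2-methylallyl termini and leave the vinyl group on the quaternary carbon alone.

**10 ⇒ 7 (through 9 and 8).** The C1–C5 bond is cut as a [3,3] retron: a quaternary carbon bearing a vinyl group next to the α-carbon of a carboxyl derivative. This traces C1 and C5 back to one existing stereocentre (C6) and one alkene geometry, and makes the branch convergent. The forward step needs a defined enolate geometry, a chair transition state and control of the enolate face by C6; a chelated dianion (8) supplies all three and cannot eliminate the β-oxygen.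

**7 ⇒ 6 + 3.** The ester C–O bond is cut to give two small fragments of comparable size. The forward ester exchange must leave the β-hydroxy ester intact (no dehydration, no retro-aldol).

**6 ⇒ 5 ⇒ 4.** The C7–C8 bond is cut as an epoxide opening by an isopropenyl nucleophile, and the epoxide is traced to a commercial chlorohydrin, which supplies C6 as a single enantiomer. The forward opening must occur at the terminal epoxide carbon without attack on the ester or base-induced epoxide isomerisation.

**3 ⇒ 1 (through 2).** The C–CH3 and C–CH2OH bonds across the trisubstituted alkene are cut, leading to a terminal alkyne. Syn carbometalation fixes the (E) geometry that the chair transition state later translates into the C1 configuration. The forward step must be regioselective (methyl to the internal carbon) and must spare the terminal alkene.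

## Other disconnections considered

**Alternative 1:** The seven-membered ring is cut at C1–C10 and C6–C7, leading back to the cyclopentenyl diazoacetate A1 (C4 silyl ether and C1 methyl already on the five-membered ring) and isoprene A2.
- Forward step: Rh2(DOSP)4, of the enantiomeric series that leads to A3, would convert A1 into a vinylcarbenoid that cyclopropanates the 1,1-disubstituted double bond of A2. The cis-divinylcyclopropane would then undergo Cope rearrangement through a boat transition state to the fused cyclohepta-1,4-diene ester A3.
- In its favour: two C–C bonds, the seven-membered ring, the quaternary C1 and the C8=C9 alkene with its methyl correctly placed arise in one catalytic operation, and the C4 carbinol is settled early. On bond-forming economy of the key step this alternative is the better plan.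
- Against it here:
  - C6 emerges as an sp2 carbon bearing an ester, so a carbon substituent would have to be degraded to oxygen.
  - C5 and C6 would have to be set afterwards by reduction of a tetrasubstituted conjugated alkene, with both the trans fusion and the C6 oxygen orientation required.
  - The tertiary silyl ether of A1 and A3 is allylic and prone to ionisation.
  - The resident C4 stereocentre and the chiral catalyst may oppose each other at C1.
  - The carbenoid must choose the substituted over the unsubstituted double bond of A2.
- Comparison: structurally it solves C1 and the ring at once but leaves C5 and C6 open, whereas the chosen plan fixes C1, C5 and C6 together from one purchased stereocentre. Mechanistically both key steps are stereospecific and well founded, so the two are equal there. In step economy, the operations needed after A3 are expected to outweigh what the key step gains.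

**Alternative 2:** The C1–C5 bond is cut and C1 is reconnected to C6, turning the hydroazulene into the trans-decalin epoxy silyl ether A4 (silyloxy group on the fusion carbon C6, C4–C5 epoxide).
- Forward step: BF3·OEt2 would open the epoxide at C5 while C1 migrates from C6 to C5 with inversion at C5 (semipinacol rearrangement of a 2,3-epoxy silyl ether), giving the β-hydroxy ketone A5.
- In its favour: C4 with its isopropyl and hydroxyl groups, C5 and the C6 oxidation level come from one stereospecific step on a ring system with mature annulation chemistry. From A5 only a hydroxyl-directed 1,3-anti reduction (for example Me4NBH(OAc)3) and the acylation would remain. That end game is shorter than the three steps after the key step of the chosen plan, and on this point the alternative is the better one.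
- Against it here:
  - The distal epoxide carbon C4 is tertiary and the proximal C5 is secondary, so ionisation at C4 (followed by hydride shift or elimination) competes with the wanted C5–O cleavage.
  - The configuration of A5 requires the epoxide on the face of the angular methyl and anti to the C6 oxygen. It therefore cannot be installed by hydroxyl-directed epoxidation and must be made in preference to the C8=C9 alkene.
  - In the chair trans-decalin the bond antiperiplanar to C5–O is the axial C6–O bond, not C6–C1, so migration of C1 needs a higher-energy conformer.
  - A5 is a β-hydroxy ketone with a β,γ-alkene, open to retro-aldol cleavage, dehydration and alkene migration under the same Lewis acid.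
- Comparison: structurally it handles C4, which the chosen plan leaves to a late organometallic addition, but four stereocentres must be built in A4 to obtain three in A5. Mechanistically the hydroacylation has no comparable regiochemical ambiguity. In step economy the short end game is offset by the longer route to A4.

**Alternative 3:** The C6–C7 and C7–C8 bonds are cut, removing C7 and leaving the hydrindenone silyl ether A6.
- Forward step: trimethylsilyldiazomethane A7 with BF3·OEt2 would add to the C8 carbonyl of A6, and the alkenyl carbon C6 would migrate (Tiffeneau–Demjanov-type homologation) to give the β,γ-unsaturated cycloheptenone A8.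
- In its favour: the quaternary C1 comes from a proline-catalysed annulation on cheap material. In catalyst economy this is better than the stoichiometric chirality transfer of the chosen plan. The five-membered ring is already present, and hydroboration of the C5=C6 alkene of A8 from the face opposite the angular methyl could place H at C5 and oxygen at C6 with the required relative configuration in one step.
- Against it here:
  - Alkenyl versus alkyl migration is not secured.
  - The non-conjugated ketone A8 is more electrophilic than the enone A6 and invites a second homologation, and its alkene can move into conjugation.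
  - After A8 the C8 carbonyl must still become the C8-methyl alkene with C8=C9 regiochemistry, while enolisation prefers C7.
  - The C4 oxygen must be oxidised and isopropylated late, so the β-oxygenated C4 ketone problem of the chosen plan returns.
  - A correction is needed: a proline-catalysed annulation puts the five-ring oxygen next to the quaternary carbon (C2 in this numbering), whereas A6 and A8 carry it on C4. A6 as drawn therefore needs an oxygen transposition or a different origin.
- Comparison: structurally it starts with C1 and one ring but has C5, C6, C4 and the alkene still to do. Mechanistically the migration selectivity is less predictable than the insertion selectivity of the hydroacylation. In step economy an estimated eight to ten steps would follow A8, against three after the chosen key step.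

Key step: step 9

## Remarks before the steps

- The structures used for the key step (13 and 14) were checked atom by atom against the target. Vinyl and formyl are trans, formyl and silyloxy are trans, and the descriptors are consistent with (3R,3aS,4S,8aR) in the target. No change was needed.
- An entry to 13 through a (4+3) cycloaddition of isoprene with a 2-silyloxy enal, followed by α-vinylation and methoxymethylenation, is not used, for two reasons:
  - The polarisation of both partners points to bonding of the methyl-substituted terminus of isoprene to the enal β-carbon, which would put the ring methyl on C9 instead of C8.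
  - The cycloadduct would be racemic with C6 already set, so an enantioselective vinylation at the other α-carbon could not give one diastereomer.
- Instead, C1, C5 and C6 are set before ring closure by a chirality-transferring Claisen rearrangement, and the β-silyloxy aldehyde is formed only in the step before it is used.
- Assumption: pent-1-en-4-yne (1) and 2,2-dimethyl-4H-1,3-benzodioxin-4-one (17) are taken as purchasable. Each is otherwise one known operation from allyl bromide and an ethynyl Grignard reagent, or from salicylic acid, acetone and trifluoroacetic anhydride.

## Steps

Step 1
Reactants: 1 pent-1-en-4-yne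
Product: 3 (2E)-3-methylhexa-2,5-dien-1-ol, via alkenyldimethylalane 2 (not isolated)
Conditions: Me3Al (2.5 equiv), Cp2ZrCl2 (0.25 equiv), CH2Cl2, 0 °C → rt; n-BuLi, THF, −78 °C; (CH2O)n, −78 °C → rt; aq. HCl
Reagents that add atoms: trimethylaluminium, C[Al](C)C; paraformaldehyde (as formaldehyde), C=O
Why: Zirconium-catalysed methylalumination (Negishi carboalumination) adds methyl and aluminium syn across the terminal alkyne with methyl on the internal carbon, and the ate complex of 2 is hydroxymethylated with retention, so 3 should have the (E) geometry; the isolated terminal alkene carbometalates far more slowly than the alkyne.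

Step 2
Reactants: 4 ethyl (3R)-4-chloro-3-hydroxybutanoate
Product: 5 ethyl 2-[(2R)-oxiran-2-yl]acetate
Conditions: Ag2O (1.5 equiv), 1,2-dimethoxyethane, 60 °C, dark
Reagents that add atoms: none
Why: Silver-assisted intramolecular Williamson etherification of a chlorohydrin; halide abstraction without strong base avoids the base-induced isomerisation of the β,γ-epoxy ester to the γ-hydroxy enoate, and the stereocentre is not touched.

Step 3
Reactants: 5 ethyl 2-[(2R)-oxiran-2-yl]acetate
Product: 6 ethyl (3S)-3-hydroxy-5-methylhex-5-enoate
Conditions: CH2=C(Me)MgBr (2 equiv), CuI (10 mol %), THF, −40 → −20 °C; aq. NH4Cl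
Reagents that add atoms: isopropenylmagnesium bromide, C=C(C)[Mg]Br
Why: Copper-catalysed Grignard opening of a terminal epoxide at its primary carbon (SN2), a known way to make β-hydroxy esters from β,γ-epoxy esters; the carbinol carbon keeps its configuration and the descriptor changes from R to S only because the CIP priorities change; low temperature favours epoxide opening over addition to the ester.

Step 4
Reactants: 6 ethyl (3S)-3-hydroxy-5-methylhex-5-enoate; 3 (2E)-3-methylhexa-2,5-dien-1-ol
Product: 7 (2E)-3-methylhexa-2,5-dien-1-yl (3S)-3-hydroxy-5-methylhex-5-enoate
Conditions: 3 (2 equiv), Ti(OEt)4 (0.2 equiv), toluene, 100 °C, EtOH distilled off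
Reagents that add atoms: none
Why: Titanate-mediated transesterification under neutral conditions, a method compatible with β-hydroxy esters (no dehydration, no retro-aldol); the primary allylic alcohol in excess outcompetes the secondary hydroxyl of 6, and removal of ethanol drives the exchange.

Step 5
Reactants: 7 (2E)-3-methylhexa-2,5-dien-1-yl (3S)-3-hydroxy-5-methylhex-5-enoate
Product: 10 (2R,3S)-5-methyl-2-[(3S)-3-methylhexa-1,5-dien-3-yl]hex-5-ene-1,3-diol, via dilithium enolate alkoxide 8 (not isolated), via rearranged hydroxy acid salt 9 (not isolated)
Conditions: LDA (2.3 equiv), THF, −78 °C; → 25 °C then 50 °C; LiAlH4, 0 → 65 °C; Rochelle salt work-up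
Reagents that add atoms: none
Why: Dianionic ester-enolate Claisen rearrangement of an allyl β-hydroxy ester (Ireland–Claisen family): the lithium chelate 8 fixes the enolate geometry (C6 cis to the enolate oxygen) and cannot eliminate the β-oxygen; in the chair transition state the (E)-alkene places C10 equatorial and the methyl axial, and the allyl terminus bonds to C5 on the chelate face away from the C7 chain, as electrophiles do in Fráter–Seebach alkylation, so C6 sets C5 (anti) and C1. LiAlH4 then reduces the carboxylate of 9 in the same flask, a standard reduction that leaves the three alkenes alone.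

Step 6
Reactants: 10 (2R,3S)-5-methyl-2-[(3S)-3-methylhexa-1,5-dien-3-yl]hex-5-ene-1,3-diol
Product: 11 (1S,6S,7R)-6-ethenyl-7-(hydroxymethyl)-3,6-dimethylcyclohept-3-en-1-ol
Conditions: second-generation Grubbs catalyst RuCl2(H2IMes)(PCy3)(=CHPh) (5 mol %), CH2Cl2 (0.005 M), 40 °C
Reagents that add atoms: none
Why: Ring-closing metathesis: the ruthenium carbene should load at the unhindered allyl terminus and close onto the 1,1-disubstituted alkene, giving the trisubstituted cycloheptene (C8=C9) with loss of ethene; the vinyl group on the quaternary carbon is too hindered to initiate, and its closure with the allyl-derived carbene would require a four-membered ring, so it should remain a spectator.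

Step 7
Reactants: 11 (1S,6S,7R)-6-ethenyl-7-(hydroxymethyl)-3,6-dimethylcyclohept-3-en-1-ol
Product: 12 (1S,2S,7S)-2-ethenyl-7-hydroxy-2,5-dimethylcyclohept-4-ene-1-carbaldehyde
Conditions: TEMPO (0.1 equiv), PhI(OAc)2 (1.1 equiv), CH2Cl2, rt
Reagents that add atoms: none
Why: Oxoammonium (TEMPO) oxidation with PhI(OAc)2 as terminal oxidant is selective for primary over secondary alcohols and stops at the aldehyde; the nearly neutral medium should not epimerise C5, where the formyl group is in any case trans to both neighbours.

Step 8
Reactants: 12 (1S,2S,7S)-2-ethenyl-7-hydroxy-2,5-dimethylcyclohept-4-ene-1-carbaldehyde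
Product: 13 (1S,2S,7S)-7-[(tert-butyldimethylsilyl)oxy]-2-ethenyl-2,5-dimethylcyclohept-4-ene-1-carbaldehyde
Conditions: TBSOTf (1.2 equiv), 2,6-lutidine (2 equiv), CH2Cl2, −78 °C
Reagents that add atoms: tert-butyldimethylsilyl trifluoromethanesulfonate, CC(C)(C)[Si](C)(C)OS(=O)(=O)C(F)(F)F
Why: Silylation of a hindered secondary alcohol with a silyl triflate and a hindered pyridine base, routine for β-hydroxy aldehydes at low temperature; the buffered, non-nucleophilic conditions should avoid β-elimination and epimerisation.

Step 9
Reactants: 13 (1S,2S,7S)-7-[(tert-butyldimethylsilyl)oxy]-2-ethenyl-2,5-dimethylcyclohept-4-ene-1-carbaldehyde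
Product: 14 (3aR,8S,8aS)-8-[(tert-butyldimethylsilyl)oxy]-3a,6-dimethyl-3,3a,4,7,8,8a-hexahydroazulen-1(2H)-one
Conditions: [Rh(nbd)(dppe)]BF4 (5 mol %), H2 then Ar (gives [Rh(dppe)(acetone)2]BF4), acetone–CH2Cl2, 25 °C
Reagents that add atoms: none
Why: Monovalent rhodium adds oxidatively into the formyl C–H bond to give an acyl hydride of trivalent rhodium; the C1 vinyl group coordinates and inserts into Rh–H with the metal going to the terminal carbon C3, giving a six-membered acyl–alkyl rhodacycle, and reductive elimination forms C3–C4. The closest known reaction type is the cationic rhodium–bisphosphine-catalysed intramolecular hydroacylation of 4-pentenals to cyclopentanones, including 2- and 3-substituted examples. The five-membered ring is closed by C–C reductive elimination from the rhodacycle; both vinyl carbons end up inside the ring (an endo-type closure), which is why the metallacycle path is needed. No stereocentre is created: C4 becomes a carbonyl carbon and C1, C5 and C6 are carried over, so the trans fusion follows from the trans vinyl/formyl relationship set in step 5. The step needs chemoselectivity for the vinyl group over C8=C9, anti-Markovnikov insertion, cyclisation faster than decarbonylation, and no epimerisation at C5. The ring alkene stands in a 5-hexenal relationship to the aldehyde and is trisubstituted, so it should not insert; Markovnikov insertion would lead to a four-membered ring and is disfavoured; the quaternary C1 and the branched C5 compress the tether and favour ring closure over CO extrusion. The medium is neutral and the counter-ion weakly coordinating, so the β-silyloxy aldehyde should neither epimerise nor eliminate.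

Step 10
Reactants: 14 (3aR,8S,8aS)-8-[(tert-butyldimethylsilyl)oxy]-3a,6-dimethyl-3,3a,4,7,8,8a-hexahydroazulen-1(2H)-one
Product: 15 (1R,3aR,8S,8aS)-8-[(tert-butyldimethylsilyl)oxy]-3a,6-dimethyl-1-(propan-2-yl)-1,2,3,3a,4,7,8,8a-octahydroazulen-1-ol
Conditions: i-PrMgCl (3 equiv), CeCl3 (3 equiv, dried), THF, −78 → −40 °C; aq. NH4Cl
Reagents that add atoms: isopropylmagnesium chloride, CC(C)[Mg]Cl
Why: Organocerium 1,2-addition to an enolisable ketone: the weakly basic cerium reagent should add rather than enolise toward C5 or transfer hydride; the axial C1 methyl shields one face of the cyclopentanone while the C6 silyloxy group lies near the ring plane, so attack from the face of H5 should give the C4 hydroxyl cis to the angular methyl (4R in the target).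

Step 11
Reactants: 15 (1R,3aR,8S,8aS)-8-[(tert-butyldimethylsilyl)oxy]-3a,6-dimethyl-1-(propan-2-yl)-1,2,3,3a,4,7,8,8a-octahydroazulen-1-ol
Product: 16 (1R,3aR,8S,8aS)-3a,6-dimethyl-1-(propan-2-yl)-1,2,3,3a,4,7,8,8a-octahydroazulene-1,8-diol
Conditions: Bu4NF (3 equiv), THF, 25 → 50 °C
Reagents that add atoms: none
Why: Fluoride cleavage of the silyl ether; no acid is used, so the tertiary alcohol should not dehydrate, and any 1,3-silyl shift to the C4 oxygen is harmless because fluoride removes the group from either position.

Step 12
Reactants: 16 (1R,3aR,8S,8aS)-3a,6-dimethyl-1-(propan-2-yl)-1,2,3,3a,4,7,8,8a-octahydroazulene-1,8-diol; 17 2,2-dimethyl-4H-1,3-benzodioxin-4-one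
Product: 18 (3R,3aS,4S,8aR)-3-hydroxy-6,8a-dimethyl-3-(propan-2-yl)-1,2,3,3a,4,5,8,8a-octahydroazulen-4-yl 2-hydroxybenzoate
Conditions: NaN(SiMe3)2 (1.2 equiv), THF, 0 °C; 17 (1.3 equiv), 0 °C → rt; aq. NH4Cl
Reagents that add atoms: none
Why: Alkoxide acyl transfer from a salicylic acid acetonide, a known way to make salicylate esters: the C6 alkoxide adds to the carbonyl of 17, the hemiketal alkoxide collapses with loss of acetone, and the phenoxide formed is the thermodynamic sink. The tertiary C4 hydroxyl is too hindered to compete, and the free phenol appears without a separate deprotection.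

## Compound list

1 | pent-1-en-4-yne | C=CCC#C | starting material
2 | [(1E)-2-methylpenta-1,4-dien-1-yl]dimethylalumane | C[Al](C)/C=C(\C)CC=C | intermediate (not isolated)
3 | (2E)-3-methylhexa-2,5-dien-1-ol | OC/C=C(\C)CC=C | intermediate
4 | ethyl (3R)-4-chloro-3-hydroxybutanoate | CCOC(=O)C[C@@H](O)CCl | starting material
5 | ethyl 2-[(2R)-oxiran-2-yl]acetate | CCOC(=O)C[C@@H]1CO1 | intermediate
6 | ethyl (3S)-3-hydroxy-5-methylhex-5-enoate | CCOC(=O)C[C@@H](O)CC(C)=C | intermediate
7 | (2E)-3-methylhexa-2,5-dien-1-yl (3S)-3-hydroxy-5-methylhex-5-enoate | C=C(C)C[C@H](O)CC(=O)OC/C=C(\C)CC=C | intermediate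
8 | dilithium (Z)-enolate alkoxide of 7 (chelated dianion) | C=C(C)C[C@H]([O-])/C=C(\[O-])OC/C=C(\C)CC=C.[Li+].[Li+] | intermediate (not isolated)
9 | (2S,3S)-3-hydroxy-5-methyl-2-[(3S)-3-methylhexa-1,5-dien-3-yl]hex-5-enoic acid (present as its dilithium salt) | C=CC[C@@](C)(C=C)[C@H](C(=O)O)[C@@H](O)CC(C)=C | intermediate (not isolated)
10 | (2R,3S)-5-methyl-2-[(3S)-3-methylhexa-1,5-dien-3-yl]hex-5-ene-1,3-diol | C=CC[C@@](C)(C=C)[C@H](CO)[C@@H](O)CC(C)=C | intermediate
11 | (1S,6S,7R)-6-ethenyl-7-(hydroxymethyl)-3,6-dimethylcyclohept-3-en-1-ol | CC1=CC[C@@](C)(C=C)[C@H](CO)[C@@H](O)C1 | intermediate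
12 | (1S,2S,7S)-2-ethenyl-7-hydroxy-2,5-dimethylcyclohept-4-ene-1-carbaldehyde | CC1=CC[C@@](C)(C=C)[C@H](C=O)[C@@H](O)C1 | intermediate
13 | (1S,2S,7S)-7-[(tert-butyldimethylsilyl)oxy]-2-ethenyl-2,5-dimethylcyclohept-4-ene-1-carbaldehyde | CC1=CC[C@@](C)(C=C)[C@H](C=O)[C@@H](O[Si](C)(C)C(C)(C)C)C1 | intermediate (key-step precursor)
14 | (3aR,8S,8aS)-8-[(tert-butyldimethylsilyl)oxy]-3a,6-dimethyl-3,3a,4,7,8,8a-hexahydroazulen-1(2H)-one | CC1=CC[C@@]2(C)CCC(=O)[C@@H]2[C@@H](O[Si](C)(C)C(C)(C)C)C1 | intermediate (key-step product)
15 | (1R,3aR,8S,8aS)-8-[(tert-butyldimethylsilyl)oxy]-3a,6-dimethyl-1-(propan-2-yl)-1,2,3,3a,4,7,8,8a-octahydroazulen-1-ol | CC1=CC[C@@]2(C)CC[C@@](O)(C(C)C)[C@@H]2[C@@H](O[Si](C)(C)C(C)(C)C)C1 | intermediate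
16 | (1R,3aR,8S,8aS)-3a,6-dimethyl-1-(propan-2-yl)-1,2,3,3a,4,7,8,8a-octahydroazulene-1,8-diol | CC1=CC[C@@]2(C)CC[C@@](O)(C(C)C)[C@@H]2[C@@H](O)C1 | intermediate
17 | 2,2-dimethyl-4H-1,3-benzodioxin-4-one | CC1(C)OC(=O)c2ccccc2O1 | starting material
18 | (3R,3aS,4S,8aR)-3-hydroxy-6,8a-dimethyl-3-(propan-2-yl)-1,2,3,3a,4,5,8,8a-octahydroazulen-4-yl 2-hydroxybenzoate | CC1=CC[C@@]2(C)CC[C@@](O)(C(C)C)[C@@H]2[C@@H](OC(=O)c2ccccc2O)C1 | target

## Step count and least certain steps

Total: 12 steps. Longest linear sequence: 11 steps (steps 2–12, from 4); step 1 is a one-step branch that joins at step 4.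

**Step 9 (key step).** The most likely failure is decarbonylation of the acyl rhodium hydride, which also deactivates the catalyst as a carbonyl complex, because insertion of a vinyl group that sits on a quaternary carbon may be slow. Fallback from 13 back to 14 without hydroacylation: addition of vinylmagnesium bromide to 13 gives the divinyl carbinol F1 (both C4 epimers, of no consequence). Ring-closing metathesis between the two vinyl groups with the second-generation Grubbs catalyst closes the cyclopentenol F2. Oxidation with Dess–Martin periodinane gives the enone F3, and conjugate reduction with [(Ph3P)CuH]6 gives 14.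

**Step 5.** The most likely failure is slow rearrangement of the dianion (the [3,3] shift must build a quaternary carbon), which leaves time for enolate decomposition, or incomplete face control if the chelate is loosened on warming. Fallback from 7 back to 10: silylation (TBSCl, imidazole) gives the silyl ether F4. A conventional Ireland–Claisen rearrangement through the (Z)-silyl ketene acetal (LDA, THF–DMPU, Me3SiCl, then warming) gives the silyloxy acid F5. LiAlH4 reduction gives the mono-protected diol F6, and Bu4NF returns 10.

**Step 10.** The most likely failures are enolisation toward C5 with loss of the β-silyloxy group, or hydride transfer from the secondary organometallic, both favoured by the crowded ketone; erosion of facial selectivity is the second concern. Fallback from 14 back to 15: addition of the sp2 reagent 2-propenyllithium–CeCl3, which has no hydride to transfer and is smaller, gives the isopropenyl carbinol F9. Hydrogenation of the 1,1-disubstituted alkene with RhCl(PPh3)3 and H2, which should spare the trisubstituted ring alkene, gives 15.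

**Step 12.** The most likely failure is sluggish acyl transfer to the hindered C6 alkoxide, with competing acyl migration toward the C4 oxygen under base. Fallback from 16 back to 18: carbodiimide esterification (EDC, DMAP) with 2-(prop-2-en-1-yloxy)benzoic acid gives the O-allyl ester F10. Deallylation with Pd(PPh3)4 (zerovalent palladium) and morpholine gives 18 under neutral conditions that do not affect the alkene or the tertiary alcohol.

**Step 8.** The most likely failure is Lewis acid activation of the aldehyde by the silyl triflate, leading to elimination of the β-oxygen or an intramolecular carbonyl–alkene reaction. Fallback from 11 back to 13, which also bypasses 12: exhaustive silylation of 11 gives the bis-silyl ether F8. Selective cleavage of the primary silyl ether (HF·pyridine, pyridine, THF, 0 °C) gives the primary alcohol F7, and Dess–Martin oxidation gives 13.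

## Further compounds

F1 | step 9 | divinyl carbinol from addition of vinylmagnesium bromide to the formyl group of 13 (both C4 epimers) | CC1=CC[C@@](C)(C=C)[C@H](C(O)C=C)[C@@H](O[Si](C)(C)C(C)(C)C)C1
F2 | step 9 | cyclopentenol: C4 alcohol corresponding to 14 with a C2=C3 double bond (both C4 epimers) | CC1=CC[C@@]2(C)C=CC(O)[C@@H]2[C@@H](O[Si](C)(C)C(C)(C)C)C1
F3 | step 9 | enone: 14 with an additional C2=C3 double bond | CC1=CC[C@@]2(C)C=CC(=O)[C@@H]2[C@@H](O[Si](C)(C)C(C)(C)C)C1
F4 | step 5 | tert-butyldimethylsilyl ether of 7 | C=C(C)C[C@H](O[Si](C)(C)C(C)(C)C)CC(=O)OC/C=C(\C)CC=C
F5 | step 5 | C6 tert-butyldimethylsilyl ether of acid 9 | C=CC[C@@](C)(C=C)[C@H](C(=O)O)[C@@H](O[Si](C)(C)C(C)(C)C)CC(C)=C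
F6 | step 5 | C6 tert-butyldimethylsilyl ether of diol 10 (primary alcohol free) | C=CC[C@@](C)(C=C)[C@H](CO)[C@@H](O[Si](C)(C)C(C)(C)C)CC(C)=C
F7 | step 8 | C6 tert-butyldimethylsilyl ether of diol 11 (primary alcohol free) | CC1=CC[C@@](C)(C=C)[C@H](CO)[C@@H](O[Si](C)(C)C(C)(C)C)C1
F8 | step 8 | bis(tert-butyldimethylsilyl) ether of diol 11 | CC1=CC[C@@](C)(C=C)[C@H](CO[Si](C)(C)C(C)(C)C)[C@@H](O[Si](C)(C)C(C)(C)C)C1
F9 | step 10 | isopropenyl analogue of 15 (prop-1-en-2-yl in place of propan-2-yl on C4) | CC1=CC[C@@]2(C)CC[C@@](O)(C(C)=C)[C@@H]2[C@@H](O[Si](C)(C)C(C)(C)C)C1
F10 | step 12 | 2-(prop-2-en-1-yloxy)benzoate of 16 at the C6 oxygen (O-allyl ether of 18) | CC1=CC[C@@]2(C)CC[C@@](O)(C(C)C)[C@@H]2[C@@H](OC(=O)c2ccccc2OCC=C)C1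
A1 | alternative 1 | ethyl 2-diazo-2-[(5R)-2-methyl-5-(propan-2-yl)-5-(triethylsilyloxy)cyclopent-1-en-1-yl]acetate | CCOC(=O)C(=[N+]=[N-])C1=C(C)CC[C@@]1(O[Si](CC)(CC)CC)C(C)C
A2 | alternative 1 | isoprene (2-methylbuta-1,3-diene) | C=CC(C)=C
A3 | alternative 1 | ethyl (3R,8aR)-6,8a-dimethyl-3-(propan-2-yl)-3-(triethylsilyloxy)-1,2,3,5,8,8a-hexahydroazulene-4-carboxylate | CC1=CC[C@@]2(C)CC[C@@](O[Si](CC)(CC)CC)(C(C)C)C2=C(C(=O)OCC)C1
A4 | alternative 2 | trans-decalin epoxy silyl ether: C1–C6 fused decalin with C1 methyl, C6 triethylsilyloxy, C4–C5 epoxide on the face of the C1 methyl, C4 isopropyl, C8-methyl C8=C9 alkene | CC1=CC[C@@]2(C)CC[C@]3(C(C)C)O[C@@H]3[C@]2(O[Si](CC)(CC)CC)C1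
A5 | alternative 2 | (3R,3aR,8aR)-3-hydroxy-6,8a-dimethyl-3-(propan-2-yl)-2,3,3a,5,8,8a-hexahydroazulen-4(1H)-one | CC1=CC[C@@]2(C)CC[C@@](O)(C(C)C)[C@@H]2C(=O)C1
A6 | alternative 3 | (3S,7aR)-3-[(tert-butyldimethylsilyl)oxy]-7a-methyl-1,2,3,6,7,7a-hexahydro-5H-inden-5-one | O=C1CC[C@@]2(C)CC[C@H](O[Si](C)(C)C(C)(C)C)C2=C1
A7 | alternative 3 | trimethylsilyldiazomethane | C[Si](C)(C)C=[N+]=[N-]
A8 | alternative 3 | (3S,8aR)-3-[(tert-butyldimethylsilyl)oxy]-8a-methyl-2,3,5,7,8,8a-hexahydroazulen-6(1H)-one | O=C1CC[C@@]2(C)CC[C@H](O[Si](C)(C)C(C)(C)C)C2=CC1
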